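**Target 15:** (2S)-5,7-dihydroxy-2-[4-hydroxy-3-(3-methylbut-2-enyl)phenyl]-6,8-bis(3-methylbut-2-enyl)chroman-4-one. The stereodescriptor was checked against the given SMILES: O1 > C1' > C3 > H gives 2S. Flavanone numbering is used throughout (O1, C2, C3, C4, C4a, C5–C8, C8a; ring B C1'–C6').

## The problem

The chromanone ring system is simple; the difficulty lies in the substitution pattern and the single stereocentre. Three prenyl groups must be placed regiospecifically on two electron-rich rings (C6 and C8 on ring A, C3' on ring B). Direct C-alkylation of phloroglucinol-type rings with prenyl halides gives mixtures of O-, mono-C-, di-C- and dearomatised products. The only stereocentre, C2, is a benzylic ether carbon β to the C4 ketone. It epimerises by retro-oxa-Michael opening to the 2'-hydroxychalcone under base, most easily once 5-OH and 4'-OH are free. No other stereocentre can control it, so it must come from a catalyst and must not see base afterwards. Each prenyl group lies ortho to a free phenol and cyclises to a 2,2-dimethylchroman under acid, and hydrogenolysis would saturate it, so the usual phenol protecting groups create an endgame problem. The enabling feature is that each prenylated carbon is ortho to a phenolic oxygen (C6 to O5, C8 to O7, C3' to O4'), which makes three aromatic Claisen retrons, and that O5 sits peri to the C4 carbonyl, a chelation site that allows this ether to be triggered first. The target is therefore a constitutional isomer of the tris(1,1-dimethylallyl) ether 13 of the parent (2S)-trihydroxyflavanone, and the three oxygens can carry the prenyl carbons as ethers that also serve as the only protecting groups.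

## Retrosynthesis

**15 ⇒ 13.** The three aryl–CH2 bonds (C6–C1'', C8–C1'', C3'–C1'') are cut and each allyl unit is reconnected through its tertiary carbon to the neighbouring oxygen. This is preferred to three separate C–C bond formations because a [3,3] shift is ortho-specific, gives only the linear prenyl group, needs no metal, base or acid, and liberates the phenols in the same event. The precursor 13 has three identical ether groups and no C-prenyl group. The forward reaction must run O5→C6 before O7 moves; this is arranged through intermediate 14 by chelation of Eu(III) at C4=O/O5.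

**13 ⇒ 6 + 12.** The C2–C1' bond is cut. A rhodium-catalysed asymmetric 1,4-addition of arylboronic acid 12 to chromone 6 forms this bond and sets C2 in one step. This is preferred to an O1–C2 (oxa-Michael) disconnection, which has no dependable asymmetric version for unactivated chalcones. Both partners are achiral and flat. The forward reaction must tolerate three tert-allyl ethers and run near neutrality at low temperature.

**6 ⇒ 5 ⇒ 3 ⇒ 1 + 2.** The alkenes are taken back to alkynes (5), and the chromone C2 carbon is removed to give acetophenone 3 (through enaminone 4). Etherifying 5-OH of a preformed chromone is avoided because that hydroxyl is strongly chelated and hindered. In phloroacetophenone 1 one of the two ortho hydroxyls is always free of the hydrogen bond, so two ethers can be installed with chloroalkyne 2, and the remaining chelated OH later closes the pyranone ring. The alkyne level is kept through the ring closure because tert-propargyl ethers tolerate heat and mild acid that tert-allyl ethers would not.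

**12 ⇒ 9 ⇒ 8 ⇒ 7 + 2.** The C–B bond is cut to aryl bromide 9, the alkene is taken back to alkyne 8, and the ether to 4-bromophenol 7 and 2. The same etherification/semihydrogenation pair is used as on ring A. Bromine–lithium exchange is chosen over palladium borylation because Pd(0) would ionise the tert-allyl aryl ether.

## Roads not taken

**Alternative 1:** (the obvious route) Cut O1–C2 and the C2–C3 bond (the chalcone Cα=Cβ). Claisen–Schmidt condensation of a ring-A ketone and a ring-B aldehyde that already carry their prenyl groups would give chalcone A1, which closes by oxa-Michael addition. This needs three separate C-prenylations of phenols with prenyl halide, several phenol protecting groups and an acidic deprotection beside three prenyl groups. The ring closure of A1 is a reversible, largely spontaneous addition with no reliable enantioselective catalyst when no activating group is present, so the product would be racemic or need resolution. The chosen plan sets C2 by a catalytic C–C bond formation and uses no protecting groups.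

**Alternative 2:** Cut the three aryl–CH2 bonds as cross-couplings. A (2S)-triiodoflavanone A2 would be coupled three times with a prenyl-metal reagent (Stille or Suzuki–Miyaura). Iodination of ring B is hard to stop at one of two equivalent positions ortho to 4'-OH. Allyl transmetalation can give prenyl or tert-prenyl at each of three sites. Basic coupling conditions open the flavanone ring and erode C2. The sigmatropic plan has none of these selectivity questions and no base.

**Alternative 3:** Run the triple Claisen shift one stage earlier, on the open tris-ether chalcone A3. The chelated 2'-OH would fix the ring-A regiochemistry of both shifts without ambiguity, and the product would be A1. C2 would then again be formed by the uncontrolled oxa-Michael closure of A1. The chosen plan keeps the heterocycle closed from the chromone onward, so C2 is set by the arylation; the price is that the two ring-A shifts must be ordered, which the C4=O/O5 chelation site allows.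

Key step: step 8

Assumption: the facial sense of the Rh/chiral diene catalyst on chromone 6 is taken to parallel that on simple cyclic enones; the ligand antipode is chosen so that 13 is 2S, and the mirror-image ligand is used if the sense proves opposite.

## Route

Step 1
Reactants: 1 1-(2,4,6-trihydroxyphenyl)ethanone; 2 3-chloro-3-methylbut-1-yne
Product: 3 1-[2-hydroxy-4,6-bis(2-methylbut-3-yn-2-yloxy)phenyl]ethanone
Conditions: 2 (2.3 equiv), DBU (2.5 equiv), CuCl2·2H2O (1 mol %), MeCN, 0 °C
Reagents that add atoms: none
Why: Copper-catalysed propargylic etherification of phenols, which forms tertiary aryl ethers that SN2 chemistry cannot. The para hydroxyl and one ortho hydroxyl should react while the third stays locked in the hydrogen bond to the acetyl group, the usual pattern of bis-O-alkylation of phloroacetophenone.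

Step 2
Reactants: 3 1-[2-hydroxy-4,6-bis(2-methylbut-3-yn-2-yloxy)phenyl]ethanone
Product: 5 5,7-bis(2-methylbut-3-yn-2-yloxy)chromen-4-one, via enaminone 4 (not isolated)
Conditions: DMF-DMA, PhMe, 85 °C; evaporate; AcOH, 50 °C
Reagents that add atoms: N,N-dimethylformamide dimethyl acetal, COC(OC)N(C)C
Why: Enaminone chromone synthesis: condensation at the acetyl methyl group, then acid-promoted addition–elimination by the chelated hydroxyl with loss of dimethylamine. The ethers are kept at the alkyne level here because tert-propargyl aryl ethers withstand this temperature and acetic acid.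

Step 3
Reactants: 5 5,7-bis(2-methylbut-3-yn-2-yloxy)chromen-4-one
Product: 6 5,7-bis(2-methylbut-3-en-2-yloxy)chromen-4-one
Conditions: H2 (1 atm), Lindlar catalyst, quinoline, EtOAc, rt
Reagents that add atoms: none
Why: Lindlar semihydrogenation of terminal alkynes. The poisoned catalyst should leave the chromone C2=C3 bond (a vinylogous ester) and the new vinyl groups untouched when hydrogen uptake is stopped at two equivalents.

Step 4
Reactants: 7 4-bromophenol; 2 3-chloro-3-methylbut-1-yne
Product: 8 1-bromo-4-(2-methylbut-3-yn-2-yloxy)benzene
Conditions: 2 (1.2 equiv), DBU (1.3 equiv), CuCl2·2H2O (1 mol %), MeCN, 0 °C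
Reagents that add atoms: none
Why: The same copper-catalysed propargylic etherification as in step 1, on a simple phenol with no competing site.

Step 5
Reactants: 8 1-bromo-4-(2-methylbut-3-yn-2-yloxy)benzene
Product: 9 1-bromo-4-(2-methylbut-3-en-2-yloxy)benzene
Conditions: H2 (1 atm), Lindlar catalyst, quinoline, EtOAc, rt
Reagents that add atoms: none
Why: Lindlar semihydrogenation; the poisoned catalyst at 1 atm should not hydrogenolyse the aryl bromide. The acidic alkyne hydrogen is removed before the lithiation of step 6.

Step 6
Reactants: 9 1-bromo-4-(2-methylbut-3-en-2-yloxy)benzene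
Product: 12 [4-(2-methylbut-3-en-2-yloxy)phenyl]boronic acid, via aryllithium 10 (not isolated), via lithium triisopropoxyborate 11 (not isolated)
Conditions: n-BuLi, THF, −78 °C; B(OiPr)3, −78 °C to rt; sat. aq. NH4Cl
Reagents that add atoms: triisopropyl borate, CC(C)OB(OC(C)C)OC(C)C; water, O
Why: Bromine–lithium exchange and borate trapping. The ether has no α-hydrogen for a Wittig rearrangement, and the neutral hydrolysis spares the acid-sensitive tert-allyl ether; palladium borylation is avoided because Pd(0) would ionise that ether.

Step 7
Reactants: 6 5,7-bis(2-methylbut-3-en-2-yloxy)chromen-4-one; 12 [4-(2-methylbut-3-en-2-yloxy)phenyl]boronic acid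
Product: 13 (2S)-5,7-bis(2-methylbut-3-en-2-yloxy)-2-[4-(2-methylbut-3-en-2-yloxy)phenyl]chroman-4-one
Conditions: [RhCl(C2H4)2]2 (1.5 mol %), Ph-bod* chiral diene (antipode giving 2S, 3.3 mol %), KOH (10 mol %), 12 (2 equiv), PhMe/H2O 10:1, 30 °C
Reagents that add atoms: none
Why: Rhodium-catalysed asymmetric 1,4-addition of an arylboronic acid to a chromone (Hayashi–Miyaura reaction): the aryl–Rh species adds to one face of C2=C3 inside the chiral diene pocket and water protonates the rhodium enolate, so C2 is set by the ligand alone. The vinyl groups are unactivated, sit on quaternary carbons and cannot isomerise, so insertion into the chromone should be much faster. The mild, nearly neutral conditions should neither open the flavanone ring nor start the Claisen shifts.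

Step 8
Reactants: 13 (2S)-5,7-bis(2-methylbut-3-en-2-yloxy)-2-[4-(2-methylbut-3-en-2-yloxy)phenyl]chroman-4-one
Product: 15 (2S)-5,7-dihydroxy-2-[4-hydroxy-3-(3-methylbut-2-enyl)phenyl]-6,8-bis(3-methylbut-2-enyl)chroman-4-one, via 5-hydroxy-6-prenyl bis-ether 14 (not isolated)
Conditions: Eu(fod)3 (10 mol %), degassed PhMe, 60 °C; then 110 °C
Reagents that add atoms: none
Why: Three aromatic Claisen ([3,3]-sigmatropic) rearrangements of aryl 1,1-dimethylallyl ethers run in one flask; the closest known reaction types are the Eu(fod)3-catalysed Claisen shift of allyl ethers peri to a flavanone carbonyl and the thermal shift of tert-prenyl aryl ethers to ortho-prenylphenols. Each shift passes through a six-membered chair transition state to an ortho-dienone that enolises, so the allyl unit arrives inverted as CH2CH=CMe2 and the oxygen is released as the free phenol; no ring is closed. No stereocentre is formed: C2 is a spectator, and the aprotic, base-free medium is chosen because its only route to epimerisation is retro-oxa-Michael opening to the chalcone. The selectivity needed is O5→C6 and O7→C8 on ring A, and it is secured by order, since Eu(III) chelates C4=O and O5 and so triggers the peri ether first, at 60 °C, toward its only free ortho carbon C6 to give 14. In 14 the C6 position is occupied, so on heating the O7 group can end only at C8; a shift to C6 would give a dienone with no enolisable hydrogen, which can only revert. Independently of the catalyst, the bulky O5 substituent must point toward C6, away from the carbonyl, and so turns the O7 substituent toward C8. The first dienone should enolise and not undergo a Cope shift to C8, because that shift would build a congested aryl–CMe2 bond. The O4' group has two equivalent ortho positions, so ring B cannot give a regioisomer, and the product needs no deprotection.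

## Compound list

1 | 1-(2,4,6-trihydroxyphenyl)ethanone (phloroacetophenone) | CC(=O)c1c(O)cc(O)cc1O | starting material
2 | 3-chloro-3-methylbut-1-yne | CC(C)(Cl)C#C | starting material
3 | 1-[2-hydroxy-4,6-bis(2-methylbut-3-yn-2-yloxy)phenyl]ethanone | CC(=O)c1c(O)cc(OC(C)(C)C#C)cc1OC(C)(C)C#C | intermediate
4 | (E)-3-(dimethylamino)-1-[2-hydroxy-4,6-bis(2-methylbut-3-yn-2-yloxy)phenyl]prop-2-en-1-one | CN(C)/C=C/C(=O)c1c(O)cc(OC(C)(C)C#C)cc1OC(C)(C)C#C | intermediate
5 | 5,7-bis(2-methylbut-3-yn-2-yloxy)chromen-4-one | O=c1ccoc2cc(OC(C)(C)C#C)cc(OC(C)(C)C#C)c12 | intermediate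
6 | 5,7-bis(2-methylbut-3-en-2-yloxy)chromen-4-one | O=c1ccoc2cc(OC(C)(C)C=C)cc(OC(C)(C)C=C)c12 | intermediate
7 | 4-bromophenol | Oc1ccc(Br)cc1 | starting material
8 | 1-bromo-4-(2-methylbut-3-yn-2-yloxy)benzene | C#CC(C)(C)Oc1ccc(Br)cc1 | intermediate
9 | 1-bromo-4-(2-methylbut-3-en-2-yloxy)benzene | C=CC(C)(C)Oc1ccc(Br)cc1 | intermediate
10 | [4-(2-methylbut-3-en-2-yloxy)phenyl]lithium | [Li]c1ccc(OC(C)(C)C=C)cc1 | intermediate
11 | lithium triisopropoxy[4-(2-methylbut-3-en-2-yloxy)phenyl]borate | [Li+].C=CC(C)(C)Oc1ccc([B-](OC(C)C)(OC(C)C)OC(C)C)cc1 | intermediate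
12 | [4-(2-methylbut-3-en-2-yloxy)phenyl]boronic acid | C=CC(C)(C)Oc1ccc(B(O)O)cc1 | intermediate
13 | (2S)-5,7-bis(2-methylbut-3-en-2-yloxy)-2-[4-(2-methylbut-3-en-2-yloxy)phenyl]chroman-4-one | O=C1C[C@@H](c2ccc(OC(C)(C)C=C)cc2)Oc2cc(OC(C)(C)C=C)cc(OC(C)(C)C=C)c12 | intermediate
14 | (2S)-5-hydroxy-6-(3-methylbut-2-enyl)-7-(2-methylbut-3-en-2-yloxy)-2-[4-(2-methylbut-3-en-2-yloxy)phenyl]chroman-4-one | O=C1C[C@@H](c2ccc(OC(C)(C)C=C)cc2)Oc2cc(OC(C)(C)C=C)c(CC=C(C)C)c(O)c12 | intermediate
15 | (2S)-5,7-dihydroxy-2-[4-hydroxy-3-(3-methylbut-2-enyl)phenyl]-6,8-bis(3-methylbut-2-enyl)chroman-4-one | CC(C)=CCc1cc([C@@H]2CC(=O)c3c(O)c(CC=C(C)C)c(O)c(CC=C(C)C)c3O2)ccc1O | target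

## Step count and risk

Total steps: 8. Longest linear sequence: 5 (steps 1, 2, 3, 7, 8; the ring-B branch, steps 4, 5, 6, 7, 8, is equally long).

**Step 8 (key step).** The most likely failure is competition between the O7 and O5 groups for C6. A misdirected first migration leads to a para-shift of a tert-prenyl group to C8 or to loss of isoprene by elimination. A second concern is slow erosion of configuration at C2 by reversible ring opening once 5-OH and 4'-OH are free at 110 °C. The fallback places all three prenyl groups before C2 exists; it sets out from 1 and 12 and returns at 15. Direct C-prenylation of 1 (prenyl bromide, DBU, THF; a known if modest reaction) would give 1-[2,4,6-trihydroxy-3,5-bis(3-methylbut-2-enyl)phenyl]ethanone F1. MOMCl/iPr2NEt would mask two hydroxyls to give 1-[2-hydroxy-4,6-bis(methoxymethoxy)-3,5-bis(3-methylbut-2-enyl)phenyl]ethanone F2. DMF-DMA would give the enaminone (E)-3-(dimethylamino)-1-[2-hydroxy-4,6-bis(methoxymethoxy)-3,5-bis(3-methylbut-2-enyl)phenyl]prop-2-en-1-one F3, which acetic acid would close to 5,7-bis(methoxymethoxy)-6,8-bis(3-methylbut-2-enyl)chromen-4-one F4. Heating 12 in toluene would effect the single, regiochemically unambiguous Claisen shift to [4-hydroxy-3-(3-methylbut-2-enyl)phenyl]boronic acid F5. Rhodium/diene 1,4-addition of F5 to F4 under the conditions of step 7 would give (2S)-2-[4-hydroxy-3-(3-methylbut-2-enyl)phenyl]-5,7-bis(methoxymethoxy)-6,8-bis(3-methylbut-2-enyl)chroman-4-one F6, and HCl/MeOH at 40 °C would remove the acetals to give 15.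

**Step 7.** The chromone carries two donor oxygens and a bulky peri ether, so carbometalation may be slow; protodeboronation of the electron-rich boronic acid could then dominate. Attack of the aryl–rhodium species on a vinyl group and partial ring opening by hydroxide are further risks. The fallback replaces asymmetric catalysis by stoichiometric organometallic addition and kinetic resolution; it sets out from 6 and 9 and returns at 13. Magnesium in THF would convert 9 into bromo[4-(2-methylbut-3-en-2-yloxy)phenyl]magnesium F7. Copper-catalysed 1,4-addition to 6 in the presence of TMSCl would give the silyl enol ether trimethyl{[5,7-bis(2-methylbut-3-en-2-yloxy)-2-[4-(2-methylbut-3-en-2-yloxy)phenyl]-2H-chromen-4-yl]oxy}silane F8, which is hydrolysed on work-up to racemic 5,7-bis(2-methylbut-3-en-2-yloxy)-2-[4-(2-methylbut-3-en-2-yloxy)phenyl]chroman-4-one F9. Noyori–Ikariya asymmetric transfer hydrogenation (Cp*Rh/TsDPEN, HCO2H/Et3N, catalyst antipode that consumes the 2R enantiomer) would reduce that half to (2R,4R)-5,7-bis(2-methylbut-3-en-2-yloxy)-2-[4-(2-methylbut-3-en-2-yloxy)phenyl]chroman-4-ol F10 and leave 13 for separation.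

**Step 1.** The phloroglucinol ring is a strong carbon nucleophile, so C-propargylation may compete with etherification. The second etherification, next to the acetyl group, may also stall at the mono-ether. The fallback changes the electrophile class and the oxidation level; it sets out from 1 and returns at 6, bypassing steps 2 and 3. Pd(PPh3)4-catalysed decarboxylative O-allylation (Tsuji–Trost) with tert-butyl 2-methylbut-3-en-2-yl carbonate in THF at 0 °C, where the phenoxide attacks the more substituted allyl terminus under kinetic control and no amine base is present, would give 1-[2-hydroxy-4,6-bis(2-methylbut-3-en-2-yloxy)phenyl]ethanone F11. DMF-DMA at no more than 60 °C would give (E)-3-(dimethylamino)-1-[2-hydroxy-4,6-bis(2-methylbut-3-en-2-yloxy)phenyl]prop-2-en-1-one F12, and acetic acid at room temperature would close it to 6.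

## Further compounds

F1 | step 8 | 1-[2,4,6-trihydroxy-3,5-bis(3-methylbut-2-enyl)phenyl]ethanone | CC(=O)c1c(O)c(CC=C(C)C)c(O)c(CC=C(C)C)c1O
F2 | step 8 | 1-[2-hydroxy-4,6-bis(methoxymethoxy)-3,5-bis(3-methylbut-2-enyl)phenyl]ethanone | CC(=O)c1c(O)c(CC=C(C)C)c(OCOC)c(CC=C(C)C)c1OCOC
F3 | step 8 | (E)-3-(dimethylamino)-1-[2-hydroxy-4,6-bis(methoxymethoxy)-3,5-bis(3-methylbut-2-enyl)phenyl]prop-2-en-1-one | CN(C)/C=C/C(=O)c1c(O)c(CC=C(C)C)c(OCOC)c(CC=C(C)C)c1OCOC
F4 | step 8 | 5,7-bis(methoxymethoxy)-6,8-bis(3-methylbut-2-enyl)chromen-4-one | O=c1ccoc2c(CC=C(C)C)c(OCOC)c(CC=C(C)C)c(OCOC)c12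
F5 | step 8 | [4-hydroxy-3-(3-methylbut-2-enyl)phenyl]boronic acid | CC(C)=CCc1cc(B(O)O)ccc1O
F6 | step 8 | (2S)-2-[4-hydroxy-3-(3-methylbut-2-enyl)phenyl]-5,7-bis(methoxymethoxy)-6,8-bis(3-methylbut-2-enyl)chroman-4-one | CC(C)=CCc1cc([C@@H]2CC(=O)c3c(OCOC)c(CC=C(C)C)c(OCOC)c(CC=C(C)C)c3O2)ccc1O
F7 | step 7 | bromo[4-(2-methylbut-3-en-2-yloxy)phenyl]magnesium | C=CC(C)(C)Oc1ccc([Mg]Br)cc1
F8 | step 7 | trimethyl{[5,7-bis(2-methylbut-3-en-2-yloxy)-2-[4-(2-methylbut-3-en-2-yloxy)phenyl]-2H-chromen-4-yl]oxy}silane (racemic) | C[Si](C)(C)OC1=CC(c2ccc(OC(C)(C)C=C)cc2)Oc2cc(OC(C)(C)C=C)cc(OC(C)(C)C=C)c12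
F9 | step 7 | racemic 5,7-bis(2-methylbut-3-en-2-yloxy)-2-[4-(2-methylbut-3-en-2-yloxy)phenyl]chroman-4-one | O=C1CC(c2ccc(OC(C)(C)C=C)cc2)Oc2cc(OC(C)(C)C=C)cc(OC(C)(C)C=C)c12
F10 | step 7 | (2R,4R)-5,7-bis(2-methylbut-3-en-2-yloxy)-2-[4-(2-methylbut-3-en-2-yloxy)phenyl]chroman-4-ol | O[C@@H]1C[C@H](c2ccc(OC(C)(C)C=C)cc2)Oc2cc(OC(C)(C)C=C)cc(OC(C)(C)C=C)c12
F11 | step 1 | 1-[2-hydroxy-4,6-bis(2-methylbut-3-en-2-yloxy)phenyl]ethanone | CC(=O)c1c(O)cc(OC(C)(C)C=C)cc1OC(C)(C)C=C
F12 | step 1 | (E)-3-(dimethylamino)-1-[2-hydroxy-4,6-bis(2-methylbut-3-en-2-yloxy)phenyl]prop-2-en-1-one | CN(C)/C=C/C(=O)c1c(O)cc(OC(C)(C)C=C)cc1OC(C)(C)C=C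
A1 | alternative 1 | (E)-3-[4-hydroxy-3-(3-methylbut-2-enyl)phenyl]-1-[2,4,6-trihydroxy-3,5-bis(3-methylbut-2-enyl)phenyl]prop-2-en-1-one | CC(C)=CCc1cc(/C=C/C(=O)c2c(O)c(CC=C(C)C)c(O)c(CC=C(C)C)c2O)ccc1O
A2 | alternative 2 | (2S)-5,7-dihydroxy-2-(4-hydroxy-3-iodophenyl)-6,8-diiodochroman-4-one | O=C1C[C@@H](c2ccc(O)c(I)c2)Oc2c(I)c(O)c(I)c(O)c12
A3 | alternative 3 | (E)-1-[2-hydroxy-4,6-bis(2-methylbut-3-en-2-yloxy)phenyl]-3-[4-(2-methylbut-3-en-2-yloxy)phenyl]prop-2-en-1-one | C=CC(C)(C)Oc1ccc(/C=C/C(=O)c2c(O)cc(OC(C)(C)C=C)cc2OC(C)(C)C=C)cc1
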